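**Strategy.** The plan cuts the two benzylic C–O bonds of the furofuran, C7–O–C9' and C7'–O–C9. C7 (on ring B) and C7' (on syringyl ring C) each sit para to an alkoxy oxygen. Each also has the hydroxymethyl oxygen of the opposite half within reach of a five-membered closure. A (2S,3S)-2,3-dibenzylbutane-1,4-diol with no heterocycle, holding only C8 and C8', should therefore be oxidised anodically at both benzylic CH2 groups. This closes both oxolane rings and sets C7 and C7' in one operation. The diol comes from Stobbe, asymmetric hydrogenation and lactone alkylation chemistry. The erythro glycerol chain follows by auxiliary-controlled syn aldol and Mitsunobu inversion at C7''.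

Key step: step 8

**Remarks before the steps**
- Numbering: ring A is the terminal guaiacyl ring on C7'', ring B the central guaiacyl ring on C7, ring C the syringyl ring on C7'. C7–C9 and C7'–C9' are the furofuran carbons and C7''–C9'' the glycerol chain. The target is (7R,8S,7'R,8'S,7''R,8''S).
- Assumption: the (R,R) antipode of Et-DuPhos is assigned by analogy with the enamide quadrant model, in which the (S,S) ligand gives the (R)-2-benzylsuccinate. Both antipodes are commercial, so an opposite sense is corrected by exchanging the ligand.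
- Remark: (7''R,8''S) is erythro, which is anti in the zigzag drawing. The furofuran centres are too remote to bias an achiral ester enolate, so C7'' and C8'' are set under auxiliary control.

**Route**

Step 1
Reactants: 1 4-(benzyloxy)-3,5-dimethoxybenzaldehyde; 2 dimethyl succinate
Product: 4 (E)-4-[4-(benzyloxy)-3,5-dimethoxyphenyl]-3-(methoxycarbonyl)but-3-enoic acid, via paraconic ester lactone 3 (not isolated)
Conditions: NaOMe, MeOH, reflux; then aq. HCl
Reagents that add atoms: none
Why: Stobbe condensation: the succinate enolate adds to the non-enolisable aldehyde, the aldolate lactonises to 3, and irreversible base-induced ring opening should give the half-ester with ring C trans to the ester group (E), which also tells the future C9' (ester) and C9 (acid) apart.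

Step 2
Reactants: 4 (E)-half-ester
Product: 5 (3S)-4-[4-(benzyloxy)-3,5-dimethoxyphenyl]-3-(methoxycarbonyl)butanoic acid
Conditions: [Rh(COD)((R,R)-Et-DuPhos)]BF4 (0.5 mol %), NaOMe (10 mol %), H2 (6 bar), MeOH, rt
Reagents that add atoms: none
Why: Asymmetric hydrogenation of an itaconate-type half-ester with a cationic rhodium bisphospholane catalyst: chelation of the alkene and the β-carboxylate to the metal lets the C2-symmetric ligand choose the alkene face and should set C8' as S, while the homogeneous catalyst leaves the aryl benzyl ether alone.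

Step 3
Reactants: 5 (3S)-half-ester
Product: 7 (4S)-4-[4-(benzyloxy)-3,5-dimethoxybenzyl]oxolan-2-one, via hydroxy acid 6 (not isolated)
Conditions: KOH (1 equiv), EtOH; CaCl2, NaBH4, EtOH, −10 °C → rt; then 2 M HCl, rt
Reagents that add atoms: none
Why: Chemoselective borohydride reduction followed by acid lactonisation: the potassium carboxylate (C9) resists Ca(BH4)2 while the methyl ester (C9') is reduced, and acidification closes 6 to the β-substituted γ-lactone with C8' untouched.

Step 4
Reactants: 8 4-(allyloxy)-3-methoxybenzaldehyde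
Product: 9 [4-(allyloxy)-3-methoxyphenyl]methanol
Conditions: NaBH4, MeOH, 0 °C
Reagents that add atoms: none
Why: Borohydride reduction of an aromatic aldehyde, to which the allyl aryl ether is inert; no stereocentre is formed.

Step 5
Reactants: 9 [4-(allyloxy)-3-methoxyphenyl]methanol
Product: 10 4-(allyloxy)-3-methoxybenzyl bromide
Conditions: PBr3, Et2O, 0 °C
Reagents that add atoms: phosphorus tribromide BrP(Br)Br
Why: Bromination of an activated benzylic alcohol with PBr3 by SN2 displacement of the phosphite ester; the electron-rich bromide is used at once without chromatography.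

Step 6
Reactants: 7 (4S)-lactone; 10 ring B benzyl bromide
Product: 12 (3S,4S)-3-[4-(allyloxy)-3-methoxybenzyl]-4-[4-(benzyloxy)-3,5-dimethoxybenzyl]oxolan-2-one, via lithium enolate 11 (not isolated)
Conditions: LiN(i-Pr)2, THF, −78 °C; then 10, DMPU, −78 → −20 °C
Reagents that add atoms: none
Why: Diastereoselective alkylation of a β-substituted γ-butyrolactone enolate: the bromide should approach the planar enolate 11 on the face opposite the C8' benzyl group, which sets C8 as S (3,4-trans).

Step 7
Reactants: 12 (3S,4S)-trans-lactone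
Product: 13 (2S,3S)-2-[4-(allyloxy)-3-methoxybenzyl]-3-[4-(benzyloxy)-3,5-dimethoxybenzyl]butane-1,4-diol
Conditions: LiAlH4, THF, 0 °C → rt
Reagents that add atoms: none
Why: Hydride reduction of the lactone to the 1,4-diol, which touches neither C8 nor C8' and spares the allyl, benzyl and methyl ethers.

Step 8
Reactants: 13 (2S,3S)-diol
Product: 15 (1R,3aS,4R,6aS)-1-[4-(allyloxy)-3-methoxyphenyl]-4-[4-(benzyloxy)-3,5-dimethoxyphenyl]tetrahydro-1H,3H-furo[3,4-c]furan (7R,8S,7'R,8'S; exo,exo), via monocyclic 7,9'-epoxylignan 14 (not isolated)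
Conditions: undivided cell, reticulated vitreous carbon anode, Pt cathode, constant current (about 1 mA cm−2), 4.0–4.4 F mol−1, LiClO4 (0.1 M), 2,6-lutidine (4 equiv), MeCN–(CF3)2CHOH 4:1, 5 mM in 13, 0 °C
Reagents that add atoms: none
Why: Proposed new method: each electron-rich ring should give up one electron at the anode, the radical cation should lose a benzylic proton to 2,6-lutidine and then a second electron, and the resulting quinoid para-alkoxybenzyl cation is taken by the primary hydroxyl of the other half while the protons leave as H2 at the cathode; the closest known reaction types are anodic benzylic C–H alkoxylation of 4-alkoxyalkylarenes and quinone-mediated oxidative cyclisation of dibenzylbutanediols to 7,9'-epoxylignans, but a double anodic closure to a furofuran has not been shown. Ring 1 (C7–O–C9'–C8'–C8) should form first, because dialkoxy ring B is the easier one to oxidise, by 5-exo-trig attack of O9' on C7 to give 14, and ring 2 (C7'–O–C9–C8–C8') closes in the same 5-exo-trig mode from the ring C cation, whereas the hydroxyl on the cation's own half could only form an oxetane. C7 is controlled by C8, since O9' adds to the cation face that leaves ring B trans to the C8 hydroxymethyl group (7R). C7' is controlled by the cis relation of the C8 and C8' side arms on ring 1, which allows only a cis-fused bicycle in which ring C takes the convex exo position (7'R), and as exo,exo is also the most stable isomer any reversible ionisation converges on 15. The step needs oxygen rather than carbon capture (aryltetralin closure through C2'/C6' or C6, biaryl coupling) and CH2 rather than product CH oxidation: the first rests on the faster five-membered O-closure in dilute, buffered solution, the second on the higher oxidation potential of an aryl group whose benzylic carbon carries the hexafluoroisopropanol-bonded ring oxygen, on the slower deprotonation of a ring methine than of a freely rotating CH2, and on stopping the charge near 4 F mol−1. O-allyl and O-benzyl are plain alkyl-type donors that keep the para stabilisation and should not be oxidised below the arene potentials.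

Step 9
Reactants: 15 O-allyl O-benzyl furofuran
Product: 16 4-[(1R,3aS,4R,6aS)-4-[4-(benzyloxy)-3,5-dimethoxyphenyl]tetrahydro-1H,3H-furo[3,4-c]furan-1-yl]-2-methoxyphenol (ring B phenol)
Conditions: Pd(PPh3)4 (5 mol %), morpholine, THF, rt
Reagents that add atoms: none
Why: Tsuji–Trost-type deallylation: zerovalent palladium ionises the allyl aryl ether to a π-allyl complex and the ring B phenoxide, morpholine takes up the allyl group, and the benzyl ether and the four stereocentres are not involved.

Step 10
Reactants: 17 (R)-4-benzyl-1,3-oxazolidin-2-one; 18 bromoacetyl bromide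
Product: 20 (R)-4-benzyl-3-(bromoacetyl)-1,3-oxazolidin-2-one, via lithium oxazolidinonide 19 (not isolated)
Conditions: n-BuLi, THF, −78 °C; then 18, −78 → 0 °C
Reagents that add atoms: none
Why: N-acylation of the lithiated oxazolidinone, in which the acyl bromide reacts far faster than the alkyl bromide; the auxiliary stereocentre is not involved.

Step 11
Reactants: 16 ring B phenol; 20 (R)-bromoacetyl imide
Product: 21 (R)-4-benzyl-3-[(aryloxy)acetyl]-1,3-oxazolidin-2-one, in which aryloxy is the ring B oxygen of 16 (O–CH2–CO–N)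
Conditions: K2CO3, acetone, rt
Reagents that add atoms: none
Why: Williamson ether synthesis: the ring B phenoxide displaces the activated α-bromide by SN2, whereas acyl transfer from the imide to a phenoxide is uphill and reversible.

Step 12
Reactants: 21 aryloxyacetyl imide; 22 4-(benzyloxy)-3-methoxybenzaldehyde
Product: 24 (R)-4-benzyl-3-[(2R,3S)-2-(ring B aryloxy)-3-[4-(benzyloxy)-3-methoxyphenyl]-3-hydroxypropanoyl]-1,3-oxazolidin-2-one (syn), via Z boron enolate 23 (not isolated)
Conditions: Bu2BOTf, Et3N, CH2Cl2, −78 → 0 °C; 22, −78 → 0 °C; then pH 7 buffer, MeOH, H2O2, 0 °C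
Reagents that add atoms: none
Why: Evans syn aldol: soft enolisation gives the Z boron enolate 23, which should react through a closed chair transition state with the auxiliary benzyl group shielding one enolate face, setting C8'' in its final spatial arrangement (2R in the imide) and C7'' as 3S, the centre that step 14 inverts.

Step 13
Reactants: 24 syn aldol imide
Product: 25 threo (7''S,8''S)-1,3-diol (ring A and ring C O-benzylated)
Conditions: LiBH4, THF, 0 °C
Reagents that add atoms: none
Why: Reductive removal of the auxiliary with LiBH4 at the exocyclic imide carbonyl gives the 1,3-diol directly; no stereocentre is touched (the C8'' descriptor changes from R to S only through the priority change) and 17 is recovered.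

Step 14
Reactants: 25 threo diol
Product: 26 erythro (7''R,8''S)-7'',9''-bis(4-nitrobenzoate)
Conditions: 4-O2NC6H4CO2H, PPh3, DIAD (each in excess), toluene–THF, −20 °C → rt
Reagents that add atoms: 4-nitrobenzoic acid O=C(O)c1ccc(cc1)[N+](=O)[O-]
Why: Mitsunobu reaction: both hydroxyls are esterified, the primary one without stereochemical consequence and the C7'' oxyphosphonium ion by SN2 with inversion (7''S to 7''R), which turns threo into erythro, while low temperature and a solvent of low polarity disfavour ionisation.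

Step 15
Reactants: 26 bis(4-nitrobenzoate)
Product: 27 erythro (7''R,8''S)-diol, the ring A, ring C di-O-benzyl ether of the target
Conditions: K2CO3 (0.2 equiv), MeOH–THF, rt
Reagents that add atoms: none
Why: Base-catalysed transesterification of two activated aryl esters with methanol breaks only acyl–oxygen bonds, so C7'' and C8'' keep their configuration.

Step 16
Reactants: 27 di-O-benzyl ether
Product: 28 target
Conditions: H2 (1 atm), 10% Pd/C, EtOAc–EtOH, rt, stopped as soon as both benzyl groups are gone
Reagents that add atoms: none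
Why: Catalytic hydrogenolysis: unhindered aryl benzyl ethers, which release phenols, are cleaved much faster than the hindered secondary benzylic C–O bonds of the furofuran and the C7'' alcohol, so timely interruption should leave all six stereocentres intact.

**Compound list**

1 | 4-(benzyloxy)-3,5-dimethoxybenzaldehyde | COc1cc(C=O)cc(OC)c1OCc1ccccc1 | starting material
2 | dimethyl succinate | COC(=O)CCC(=O)OC | starting material
3 | methyl 2-[4-(benzyloxy)-3,5-dimethoxyphenyl]-5-oxooxolane-3-carboxylate (stereoisomer mixture) | COC(=O)C1CC(=O)OC1c1cc(OC)c(OCc2ccccc2)c(OC)c1 | intermediate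
4 | (E)-4-[4-(benzyloxy)-3,5-dimethoxyphenyl]-3-(methoxycarbonyl)but-3-enoic acid | COC(=O)/C(=C/c1cc(OC)c(OCc2ccccc2)c(OC)c1)CC(=O)O | intermediate
5 | (3S)-4-[4-(benzyloxy)-3,5-dimethoxyphenyl]-3-(methoxycarbonyl)butanoic acid | COC(=O)[C@@H](Cc1cc(OC)c(OCc2ccccc2)c(OC)c1)CC(=O)O | intermediate
6 | (3S)-3-[4-(benzyloxy)-3,5-dimethoxybenzyl]-4-hydroxybutanoic acid | OC[C@@H](Cc1cc(OC)c(OCc2ccccc2)c(OC)c1)CC(=O)O | intermediate
7 | (4S)-4-[4-(benzyloxy)-3,5-dimethoxybenzyl]oxolan-2-one | O=C1C[C@H](Cc2cc(OC)c(OCc3ccccc3)c(OC)c2)CO1 | intermediate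
8 | 4-(allyloxy)-3-methoxybenzaldehyde | C=CCOc1ccc(C=O)cc1OC | starting material
9 | [4-(allyloxy)-3-methoxyphenyl]methanol | C=CCOc1ccc(CO)cc1OC | intermediate
10 | 4-(allyloxy)-3-methoxybenzyl bromide | C=CCOc1ccc(CBr)cc1OC | intermediate
11 | lithium enolate of 7 | [Li+].[O-]C1=C[C@H](Cc2cc(OC)c(OCc3ccccc3)c(OC)c2)CO1 | intermediate
12 | (3S,4S)-3-[4-(allyloxy)-3-methoxybenzyl]-4-[4-(benzyloxy)-3,5-dimethoxybenzyl]oxolan-2-one | O=C1[C@@H](Cc2ccc(OCC=C)c(OC)c2)[C@H](Cc2cc(OC)c(OCc3ccccc3)c(OC)c2)CO1 | intermediate
13 | (2S,3S)-2-[4-(allyloxy)-3-methoxybenzyl]-3-[4-(benzyloxy)-3,5-dimethoxybenzyl]butane-1,4-diol | C=CCOc1ccc(C[C@H](CO)[C@@H](CO)Cc2cc(OC)c(OCc3ccccc3)c(OC)c2)cc1OC | intermediate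
14 | [(2R,3S,4S)-2-[4-(allyloxy)-3-methoxyphenyl]-4-[4-(benzyloxy)-3,5-dimethoxybenzyl]oxolan-3-yl]methanol | C=CCOc1ccc(cc1OC)[C@@H]1OC[C@@H](Cc2cc(OC)c(OCc3ccccc3)c(OC)c2)[C@H]1CO | intermediate
15 | (1R,3aS,4R,6aS)-1-[4-(allyloxy)-3-methoxyphenyl]-4-[4-(benzyloxy)-3,5-dimethoxyphenyl]tetrahydro-1H,3H-furo[3,4-c]furan | C=CCOc1ccc(cc1OC)[C@@H]1OC[C@@H]2[C@H]1CO[C@H]2c1cc(OC)c(OCc2ccccc2)c(OC)c1 | intermediate
16 | 4-[(1R,3aS,4R,6aS)-4-[4-(benzyloxy)-3,5-dimethoxyphenyl]tetrahydro-1H,3H-furo[3,4-c]furan-1-yl]-2-methoxyphenol | COc1cc(ccc1O)[C@@H]1OC[C@@H]2[C@H]1CO[C@H]2c1cc(OC)c(OCc2ccccc2)c(OC)c1 | intermediate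
17 | (R)-4-benzyl-1,3-oxazolidin-2-one | O=C1N[C@H](Cc2ccccc2)CO1 | starting material
18 | bromoacetyl bromide | BrCC(Br)=O | starting material
19 | lithium salt of 17 | [Li+].O=C1[N-][C@H](Cc2ccccc2)CO1 | intermediate
20 | (R)-4-benzyl-3-(bromoacetyl)-1,3-oxazolidin-2-one | BrCC(=O)N1[C@H](Cc2ccccc2)COC1=O | intermediate
21 | (R)-4-benzyl-3-[(ring B aryloxy)acetyl]-1,3-oxazolidin-2-one derived from 16 | COc1cc(ccc1OCC(=O)N1[C@H](Cc2ccccc2)COC1=O)[C@@H]1OC[C@@H]2[C@H]1CO[C@H]2c1cc(OC)c(OCc2ccccc2)c(OC)c1 | intermediate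
22 | 4-(benzyloxy)-3-methoxybenzaldehyde | COc1cc(C=O)ccc1OCc1ccccc1 | starting material
23 | (Z)-dibutylboron enolate of 21 | CCCCB(CCCC)O/C(=C\Oc1ccc(cc1OC)[C@@H]1OC[C@@H]2[C@H]1CO[C@H]2c1cc(OC)c(OCc2ccccc2)c(OC)c1)N1[C@H](Cc2ccccc2)COC1=O | intermediate
24 | (2R,3S)-syn aldol imide, (R)-auxiliary | COc1cc(ccc1OCc1ccccc1)[C@H](O)[C@H](C(=O)N1[C@H](Cc2ccccc2)COC1=O)Oc1ccc(cc1OC)[C@@H]1OC[C@@H]2[C@H]1CO[C@H]2c1cc(OC)c(OCc2ccccc2)c(OC)c1 | intermediate
25 | threo (7''S,8''S)-diol, ring A and ring C O-benzylated | COc1cc(ccc1OCc1ccccc1)[C@H](O)[C@H](CO)Oc1ccc(cc1OC)[C@@H]1OC[C@@H]2[C@H]1CO[C@H]2c1cc(OC)c(OCc2ccccc2)c(OC)c1 | intermediate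
26 | erythro (7''R,8''S)-7'',9''-bis(4-nitrobenzoate) | COc1cc(ccc1OCc1ccccc1)[C@@H](OC(=O)c1ccc(cc1)[N+](=O)[O-])[C@H](COC(=O)c1ccc(cc1)[N+](=O)[O-])Oc1ccc(cc1OC)[C@@H]1OC[C@@H]2[C@H]1CO[C@H]2c1cc(OC)c(OCc2ccccc2)c(OC)c1 | intermediate
27 | erythro (7''R,8''S)-diol, di-O-benzyl ether of the target | COc1cc(ccc1OCc1ccccc1)[C@@H](O)[C@H](CO)Oc1ccc(cc1OC)[C@@H]1OC[C@@H]2[C@H]1CO[C@H]2c1cc(OC)c(OCc2ccccc2)c(OC)c1 | intermediate
28 | target | COc1cc([C@@H](O)[C@H](CO)Oc2ccc([C@@H]3OC[C@@H]4[C@H]3CO[C@H]4c3cc(OC)c(O)c(OC)c3)cc2OC)ccc1O | target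

**Step count.** Total: 16 steps. Longest linear sequence: 13 steps (steps 1–3, 6–9, 11–16).

**Steps most likely to fail**

Step 8 (bears the label). What may go wrong:
- further oxidation at the newly formed benzylic ether C–H bonds;
- capture of a benzylic cation by the other arene instead of by oxygen;
- oxidative loss of the O-allyl or O-benzyl group.

The fallback uses only known reaction types. It sets out from 13 and comes back at 15, and it separates oxidation from ring closure. Acetylation (Ac2O, pyridine) masks the primary alcohols as the (2S,3S)-diacetate F1. Hydride abstraction with DDQ in acetic acid places an acetoxy group on C7 and on C7' to give the 7,7'-diacetoxy tetraacetate F2. This is an epimer mixture at C7 and C7', and a benzylic acetate resists a second hydride abstraction. K2CO3 in MeOH gives the tetraol F3. Camphorsulfonic acid in CH2Cl2 then brings about the classical double cyclodehydration of a 1,4-diaryl-2,3-bis(hydroxymethyl)butane-1,4-diol. Both benzylic centres equilibrate through their cations to exo,exo 15.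

Step 14. What may go wrong: the activated, electron-rich benzylic oxyphosphonium ion may ionise, so that substitution no longer inverts cleanly, or elimination may occur. The fallback sets out from 25 and comes back at 27. It corrects C7'' by oxidation and chelate-controlled reduction instead of substitution.
- TBSCl and imidazole silylate the primary hydroxyl to give the threo 9''-silyl ether F4.
- Dess–Martin periodinane gives the (8''S)-7''-ketone F5.
- Zn(BH4)2 in Et2O at −78 °C reduces the zinc chelate between the carbonyl oxygen and the C8'' aryloxy oxygen from the face opposite the silyloxymethyl group. This gives the erythro 9''-silyl ether F6.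
- Bu4NF gives 27.

Step 12. What may go wrong: incomplete enolisation, Lewis-acid-induced epimerisation at C7 or C7' of the polyether substrate, or sluggish addition to the electron-rich aldehyde. The fallback sets out from 16 and 22 and comes back at 27, bypassing steps 11–15. The aldol is run on small molecules, and the ring B oxygen is brought in afterwards by SN2 with inversion at C8'', which gives erythro directly.
- Commercial (S)-4-benzyl-1,3-oxazolidin-2-one is acylated with 18 as in step 10 to give the (S)-bromoacetyl imide F7.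
- Its dibutylboron enolate adds to 22 (the haloacetate variant of the Evans aldol) to give the syn (2S,3R)-bromohydrin imide F8.
- TBSOTf and 2,6-lutidine give the silyl ether F9.
- Phenol 16 with Cs2CO3 in DMF displaces bromide with inversion to give the anti (2R,3R)-aryloxy imide F10.
- LiBH4 gives the primary alcohol F11, and Bu4NF gives 27.

**Further compounds**

F1 | step 8 | (2S,3S)-diacetate of 13 | C=CCOc1ccc(C[C@H](COC(C)=O)[C@@H](COC(C)=O)Cc2cc(OC)c(OCc3ccccc3)c(OC)c2)cc1OC
F2 | step 8 | 7,7'-diacetoxy tetraacetate (C7 and C7' epimer mixture) | C=CCOc1ccc(C(OC(C)=O)[C@H](COC(C)=O)[C@@H](COC(C)=O)C(OC(C)=O)c2cc(OC)c(OCc3ccccc3)c(OC)c2)cc1OC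
F3 | step 8 | 1,4-diaryl-2,3-bis(hydroxymethyl)butane-1,4-diol (C7 and C7' epimer mixture) | C=CCOc1ccc(C(O)[C@H](CO)[C@@H](CO)C(O)c2cc(OC)c(OCc3ccccc3)c(OC)c2)cc1OC
F4 | step 14 | threo (7''S,8''S) 9''-O-TBS ether of 25 | COc1cc(ccc1OCc1ccccc1)[C@H](O)[C@H](CO[Si](C)(C)C(C)(C)C)Oc1ccc(cc1OC)[C@@H]1OC[C@@H]2[C@H]1CO[C@H]2c1cc(OC)c(OCc2ccccc2)c(OC)c1
F5 | step 14 | (8''S)-7''-ketone, 9''-O-TBS | COc1cc(ccc1OCc1ccccc1)C(=O)[C@H](CO[Si](C)(C)C(C)(C)C)Oc1ccc(cc1OC)[C@@H]1OC[C@@H]2[C@H]1CO[C@H]2c1cc(OC)c(OCc2ccccc2)c(OC)c1
F6 | step 14 | erythro (7''R,8''S) 9''-O-TBS ether of 27 | COc1cc(ccc1OCc1ccccc1)[C@@H](O)[C@H](CO[Si](C)(C)C(C)(C)C)Oc1ccc(cc1OC)[C@@H]1OC[C@@H]2[C@H]1CO[C@H]2c1cc(OC)c(OCc2ccccc2)c(OC)c1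
F7 | step 12 | (S)-4-benzyl-3-(bromoacetyl)-1,3-oxazolidin-2-one | BrCC(=O)N1[C@@H](Cc2ccccc2)COC1=O
F8 | step 12 | (S)-4-benzyl-3-[(2S,3R)-3-[4-(benzyloxy)-3-methoxyphenyl]-2-bromo-3-hydroxypropanoyl]-1,3-oxazolidin-2-one | COc1cc(ccc1OCc1ccccc1)[C@@H](O)[C@@H](C(=O)N1[C@@H](Cc2ccccc2)COC1=O)Br
F9 | step 12 | 3-O-TBS ether of F8 | COc1cc(ccc1OCc1ccccc1)[C@@H](O[Si](C)(C)C(C)(C)C)[C@@H](C(=O)N1[C@@H](Cc2ccccc2)COC1=O)Br
F10 | step 12 | anti (2R,3R)-2-(ring B aryloxy)-3-(TBS-oxy) imide, (S)-auxiliary | COc1cc(ccc1OCc1ccccc1)[C@@H](O[Si](C)(C)C(C)(C)C)[C@H](C(=O)N1[C@@H](Cc2ccccc2)COC1=O)Oc1ccc(cc1OC)[C@@H]1OC[C@@H]2[C@H]1CO[C@H]2c1cc(OC)c(OCc2ccccc2)c(OC)c1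
F11 | step 12 | erythro (7''R,8''S) 7''-O-TBS ether of 27 | COc1cc(ccc1OCc1ccccc1)[C@@H](O[Si](C)(C)C(C)(C)C)[C@H](CO)Oc1ccc(cc1OC)[C@@H]1OC[C@@H]2[C@H]1CO[C@H]2c1cc(OC)c(OCc2ccccc2)c(OC)c1
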